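South differs from its neighbour north-east in a single setting, the charge of partner, and I want to know what that charge does to the end of the run.

    partner + protic impurity → quenched reagent (k1 = 0.152 /M/h)
    intermediate A ⇌ intermediate B (K2 = 0.151, k2 = 0.0163 /h)
    substrate → target (k3 = 0.0122 /h)
    substrate + partner → intermediate A (k4 = 0.0467 /M/h)

- south: substrate 0.10 M; partner 0.450 M; protic impurity 0.0500 M; time 5.0 d
- north-east: substrate 0.10 M; partner 0.300 M; protic impurity 0.0500 M; time 5.0 d

- which of these there is most of at the end, counted by the substrate in it, south (target / intermediate B / intermediate A / substrate)
- which of these there is most of at the end, counted by the substrate in it, north-east (target / intermediate B / intermediate A / substrate)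
- amount of the one of these that there is most of at the end, in percent of the substrate charged, south
- amount of the one of these that there is most of at the end, in percent of the substrate charged, north-east

Substrate has two exits: alone to target, or with partner to intermediate A, which then exchanges with intermediate B. Partner is also eaten by protic impurity. In north-east the impurity's half-life at the charged partner is 15.2 h, shorter than the 26.4 h of substrate, so I treat the quench as finished and reckon with the partner it leaves free, charge minus impurity: 0.400 M in south, 0.250 M in north-east. I hold partner there, though coupling takes some and the early flask holds more.

With partner constant, substrate decays pseudo-first-order, with the target constant plus the coupling constant times free partner. The two exits then divide consumed substrate in a fixed proportion. The target constant over that sum is 39.5% in south and 51.1% in north-east. This target share, a selectivity, is what I carry.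

After 120 h the decay leaves 2.46% of substrate in south and 5.70% in north-east. The exchange has a half-life of 5.58 h, shorter than substrate's 26.4 h in north-east and its 20.9 h in south, so I take intermediate A as the coupled material divided by one plus the equilibrium constant. My reckoning then gives south 38.5% target and 51.3% intermediate A, so I commit to intermediate A. For north-east it gives 48.2% target and 40.1% intermediate A, so I commit to target.

The forecast, stepped by hand with partner falling, opens “South and north-east behave alike” and names intermediate A at 50.3% (48.5% to 52%) for south and target at 47.5% (46% to 49%) for north-east. It names the same species as I do, but its amounts differ from my 51.3% and 48.2%.

The flask gives intermediate A at 50.3% in south and target at 48.2% in north-east; target and intermediate A stand equal at a partner charge of 0.359 M, which lies below south's charge and above north-east's.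

In north-east the rate to target over the rate of coupling is 0.87 at the start and 1.0 at 0.672 d, against the 1.04 implied by the target share. At the end, target over consumed substrate reads 51.6% in north-east and 40.3% in south, against the carried 51.1% and 39.5%.

For north-east read at 30 h, the same share and decay give 48.9% of substrate left and 26.1% target. That reading shows 48.0% of substrate and 25.7% of target.

The constants were chosen freely; no experiment stands behind them.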